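**Plan**

1. Retrosynthesis: ring C is opened at O1–C2 (aryl alkyl ether). C2 is then taken off C3 (C2–C3, a one-carbon homologation of a C3 boronate). The remaining chain is cut at C3–C1′ and C4–C4a, which leaves a B-ring aryl nucleophile, a two-carbon vinylboron unit and an A-ring aryl triflate.
2. Enabling feature: C1′–C3–C4–C4a (ring B on the stereocentre C3, the C4 methylene, ring A) is a 1,2-diarylethyl unit, and the third carbon on C3 (C2) can be put in later in place of a boron atom held on C3.
3. Forward: rings A and B are bought as arenes (2,4-dihydroxybenzaldehyde; syringol, which receives the 1,1-dimethylallyl group by SN2′ arylation). They are joined across the vinyl group in one palladium-catalysed step, the chain is lengthened by CH2 at boron and oxidised, and the pyran ring C, the only ring formed, is closed last by phenoxide displacement.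
4. Stereochemistry: the single stereocentre C3 is set as S by the chiral ferrocenyl bisphosphine on palladium in the three-component coupling; the homologation is stereoretentive and no later step touches C3.

Key step: step 8

Remark: isoflavan numbering is used (O1, C2, C3, C4, C4a–C8a; primed atoms for ring B); the antipode of the MandyPhos ligand that leads to the (S)-boronate is assumed to be fixed in a first run with both commercial antipodes, and the route is written for that antipode.

**Route**

Step 1
Reactants: 1 2,6-dimethoxyphenol (syringol)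
Product: 2 1,3-dimethoxy-2-(methoxymethoxy)benzene
Conditions: NaH, MOMCl, THF, 0 °C → rt
Reagents that add atoms: chloromethyl methyl ether (MOMCl), COCCl
Why: Williamson-type O-alkylation of the sodium phenoxide with the reactive α-chloro ether should give the acetal, which masks the phenol for the organometallic steps and, being twisted between two methoxy groups, is a weak donor in the next step.

Step 2
Reactants: 2 1,3-dimethoxy-2-(methoxymethoxy)benzene
Product: 3 1,5-dibromo-2,4-dimethoxy-3-(methoxymethoxy)benzene
Conditions: NBS (2.1 equiv), MeCN, 0 °C → rt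
Reagents that add atoms: N-bromosuccinimide, O=C1CCC(=O)N1Br
Why: Electrophilic aromatic bromination should occur twice at the two equivalent positions that are ortho to one methoxy group and para to the other, because the position para to the out-of-plane OMOM group is meta to both methoxy donors, and the neutral conditions spare the acetal.

Step 3
Reactants: 4 3-methylbut-2-en-1-ol (prenol); 5 pyridine-2-carboxylic acid (picolinic acid)
Product: 6 3-methylbut-2-en-1-yl pyridine-2-carboxylate (prenyl picolinate)
Conditions: DCC, DMAP (cat.), CH2Cl2, 0 °C → rt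
Reagents that add atoms: none
Why: Steglich esterification (carbodiimide activation with DMAP acyl transfer) of a primary allylic alcohol should give the chelating allylic ester needed for γ-selective substitution.

Step 4
Reactants: 3 1,5-dibromo-2,4-dimethoxy-3-(methoxymethoxy)benzene; 6 3-methylbut-2-en-1-yl pyridine-2-carboxylate
Product: 10 1-bromo-2,4-dimethoxy-3-(methoxymethoxy)-5-(2-methylbut-3-en-2-yl)benzene, via aryllithium 7 (not isolated), via arylmagnesium bromide 8 (not isolated), via arylcopper 9 (not isolated)
Conditions: n-BuLi (1.0 equiv), THF, −78 °C; MgBr2·OEt2, −78 → −40 °C; CuBr·SMe2; then 6, −40 → 0 °C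
Reagents that add atoms: none
Why: A single bromine–lithium exchange (the monolithio arene resists a second exchange at −78 °C) followed by transmetalation to magnesium and copper should lead to anti-SN2′ allylic substitution of the picolinate, whose N,O-chelation to magnesium activates the leaving group and steers the aryl group to the γ-carbon, so that the quaternary benzylic carbon of the 1,1-dimethylallyl group is formed.

Step 5
Reactants: 11 2,4-dihydroxybenzaldehyde
Product: 12 2,4-bis(methoxymethoxy)benzaldehyde
Conditions: MOMCl (3 equiv), i-Pr2NEt, CH2Cl2, 0 °C → rt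
Reagents that add atoms: chloromethyl methyl ether (MOMCl), COCCl
Why: Base-mediated O-alkylation of both phenols with the α-chloro ether should give the bis-acetal, the hydrogen-bonded 2-OH reacting with excess reagent and longer time.

Step 6
Reactants: 12 2,4-bis(methoxymethoxy)benzaldehyde
Product: 14 2,4-bis(methoxymethoxy)phenol, via aryl formate 13 (not isolated)
Conditions: mCPBA, CH2Cl2, 0 °C → rt; aq. NaHCO3 wash; then K2CO3 (cat.), MeOH, rt
Reagents that add atoms: meta-chloroperoxybenzoic acid (mCPBA), O=C(OO)c1cccc(Cl)c1
Why: In this Dakin-type Baeyer–Villiger oxidation the electron-rich aryl group should migrate in preference to hydrogen to give the aryl formate, which is methanolysed to the phenol.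

Step 7
Reactants: 14 2,4-bis(methoxymethoxy)phenol
Product: 15 2,4-bis(methoxymethoxy)phenyl trifluoromethanesulfonate
Conditions: Tf2O, pyridine, CH2Cl2, 0 °C
Reagents that add atoms: trifluoromethanesulfonic anhydride, O=S(=O)(OS(=O)(=O)C(F)(F)F)C(F)(F)F
Why: O-Sulfonylation of the phenol with triflic anhydride under pyridine buffering should give the aryl triflate without loss of the acid-labile acetals.

Step 8
Reactants: 10 1-bromo-2,4-dimethoxy-3-(methoxymethoxy)-5-(2-methylbut-3-en-2-yl)benzene; 15 2,4-bis(methoxymethoxy)phenyl trifluoromethanesulfonate; 16 vinylboronic acid pinacol ester (4,4,5,5-tetramethyl-2-vinyl-1,3,2-dioxaborolane)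
Product: 19 (S)-2-{2-[2,4-bis(methoxymethoxy)phenyl]-1-[2,4-dimethoxy-3-(methoxymethoxy)-5-(2-methylbut-3-en-2-yl)phenyl]ethyl}-4,4,5,5-tetramethyl-1,3,2-dioxaborolane, via aryllithium 17 (not isolated), via vinylboron ate complex 18 (not isolated)
Conditions: 10, n-BuLi (0.98 equiv), THF, −78 °C; 16, −78 °C → rt; volatiles removed in vacuo; then 15, Pd(OAc)2 (2 mol %), MandyPhos (2.4 mol %), THF, 60 °C
Reagents that add atoms: none
Why: Bromine–lithium exchange on 10 and addition of aryllithium 17 to the vinylboronate give the four-coordinate ate complex 18; oxidative addition of triflate 15 to palladium(0) gives a cationic aryl-palladium(II) species that binds the vinyl group of 18 and triggers a 1,2-metalate shift in which the B-ring aryl moves from boron to the α-carbon (C3–C1′) anti to palladium, after which C(sp3)–C(sp2) reductive elimination forms C4–C4a. The closest known reaction type is the palladium-catalysed enantioselective conjunctive cross-coupling of organolithium-derived vinylboron ate complexes with aryl triflates. No ring is closed. The C3 stereocentre is set during the metalate shift by the C2-symmetric ferrocenyl bisphosphine on palladium, which differentiates the two faces of the bound alkene. The step needs the conjunctive pathway to outrun direct boron-to-palladium aryl transfer and Heck insertion: the triflate counter-ion (cationic palladium), the halide-free ate complex (1-bromobutane leaves with the volatiles before the catalyst is added) and the wide-bite-angle ligand favour the metalate shift, and the anionic, electron-rich vinyl borate should out-compete the neutral, neopentyl-type 1,1-dimethylallyl alkene for palladium.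

Step 9
Reactants: 19 (S)-2-{2-[2,4-bis(methoxymethoxy)phenyl]-1-[2,4-dimethoxy-3-(methoxymethoxy)-5-(2-methylbut-3-en-2-yl)phenyl]ethyl}-4,4,5,5-tetramethyl-1,3,2-dioxaborolane
Product: 22 (2S)-3-[2,4-bis(methoxymethoxy)phenyl]-2-[2,4-dimethoxy-3-(methoxymethoxy)-5-(2-methylbut-3-en-2-yl)phenyl]propan-1-ol, via chloromethyl ate complex 20 (not isolated), via homologated boronate 21 (not isolated)
Conditions: CH2BrCl (3 equiv), n-BuLi (2.5 equiv), THF, −78 °C → rt; then 3 M NaOH, 30 % H2O2, 0 °C → rt
Reagents that add atoms: bromochloromethane, ClCBr; hydrogen peroxide, OO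
Why: In this Matteson homologation, chloromethyllithium made in situ adds to boron and the benzylic carbon C3 migrates to CH2 with loss of chloride and retention of configuration, and alkaline peroxide then converts the new primary C–B bond into C–OH while the alkene, the acetals and C3 are untouched.

Step 10
Reactants: 22 (2S)-3-[2,4-bis(methoxymethoxy)phenyl]-2-[2,4-dimethoxy-3-(methoxymethoxy)-5-(2-methylbut-3-en-2-yl)phenyl]propan-1-ol
Product: 23 (2S)-3-[2,4-bis(methoxymethoxy)phenyl]-2-[2,4-dimethoxy-3-(methoxymethoxy)-5-(2-methylbut-3-en-2-yl)phenyl]propyl methanesulfonate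
Conditions: MsCl, Et3N, CH2Cl2, 0 °C
Reagents that add atoms: methanesulfonyl chloride, CS(=O)(=O)Cl
Why: Sulfonylation of the primary alcohol while all three phenols are still masked should activate C2 alone as the electrophile for ring closure.

Step 11
Reactants: 23 (2S)-3-[2,4-bis(methoxymethoxy)phenyl]-2-[2,4-dimethoxy-3-(methoxymethoxy)-5-(2-methylbut-3-en-2-yl)phenyl]propyl methanesulfonate
Product: 25 (3S)-3-[3-hydroxy-2,4-dimethoxy-5-(2-methylbut-3-en-2-yl)phenyl]-3,4-dihydro-2H-chromen-7-ol, via trihydroxy mesylate 24 (not isolated)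
Conditions: HCl (1.25 M in MeOH), 40 °C; evaporate; then K2CO3, degassed DMF (0.01 M), 50 °C
Reagents that add atoms: none
Why: Acid-catalysed acetal exchange should remove the three MOM groups, and carbonate then generates the ring-A 2-phenoxide, the only phenoxide that can reach C2, which closes the pyran ring by intramolecular Williamson etherification (6-exo-tet) at the primary mesylate without touching C3, so the S configuration is kept.

**Compound list**

1 | 2,6-dimethoxyphenol (syringol) | COc1cccc(OC)c1O | starting material
2 | 1,3-dimethoxy-2-(methoxymethoxy)benzene | COCOc1c(OC)cccc1OC | intermediate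
3 | 1,5-dibromo-2,4-dimethoxy-3-(methoxymethoxy)benzene | COCOc1c(OC)c(Br)cc(Br)c1OC | intermediate
4 | 3-methylbut-2-en-1-ol (prenol) | CC(C)=CCO | starting material
5 | pyridine-2-carboxylic acid (picolinic acid) | OC(=O)c1ccccn1 | starting material
6 | 3-methylbut-2-en-1-yl pyridine-2-carboxylate | CC(C)=CCOC(=O)c1ccccn1 | intermediate
7 | [5-bromo-2,4-dimethoxy-3-(methoxymethoxy)phenyl]lithium | [Li]c1cc(Br)c(OC)c(OCOC)c1OC | intermediate
8 | [5-bromo-2,4-dimethoxy-3-(methoxymethoxy)phenyl]magnesium bromide | Br[Mg]c1cc(Br)c(OC)c(OCOC)c1OC | intermediate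
9 | [5-bromo-2,4-dimethoxy-3-(methoxymethoxy)phenyl]copper(I) | [Cu]c1cc(Br)c(OC)c(OCOC)c1OC | intermediate
10 | 1-bromo-2,4-dimethoxy-3-(methoxymethoxy)-5-(2-methylbut-3-en-2-yl)benzene | C=CC(C)(C)c1cc(Br)c(OC)c(OCOC)c1OC | intermediate
11 | 2,4-dihydroxybenzaldehyde | O=Cc1ccc(O)cc1O | starting material
12 | 2,4-bis(methoxymethoxy)benzaldehyde | COCOc1ccc(C=O)c(OCOC)c1 | intermediate
13 | 2,4-bis(methoxymethoxy)phenyl formate | COCOc1ccc(OC=O)c(OCOC)c1 | intermediate
14 | 2,4-bis(methoxymethoxy)phenol | COCOc1ccc(O)c(OCOC)c1 | intermediate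
15 | 2,4-bis(methoxymethoxy)phenyl trifluoromethanesulfonate | COCOc1ccc(OS(=O)(=O)C(F)(F)F)c(OCOC)c1 | intermediate
16 | vinylboronic acid pinacol ester | C=CB1OC(C)(C)C(C)(C)O1 | starting material
17 | [2,4-dimethoxy-3-(methoxymethoxy)-5-(2-methylbut-3-en-2-yl)phenyl]lithium | [Li]c1cc(C(C)(C)C=C)c(OC)c(OCOC)c1OC | intermediate
18 | lithium [2,4-dimethoxy-3-(methoxymethoxy)-5-(2-methylbut-3-en-2-yl)phenyl](vinyl)(pinacolato)borate | [Li+].C=C[B-]1(c2cc(C(C)(C)C=C)c(OC)c(OCOC)c2OC)OC(C)(C)C(C)(C)O1 | intermediate
19 | (S)-2-{2-[2,4-bis(methoxymethoxy)phenyl]-1-[2,4-dimethoxy-3-(methoxymethoxy)-5-(2-methylbut-3-en-2-yl)phenyl]ethyl}-4,4,5,5-tetramethyl-1,3,2-dioxaborolane | C=CC(C)(C)c1cc([C@H](Cc2ccc(OCOC)cc2OCOC)B3OC(C)(C)C(C)(C)O3)c(OC)c(OCOC)c1OC | intermediate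
20 | lithium (chloromethyl)(pinacolato)borate of 19, boron on (S)-C3 | [Li+].C=CC(C)(C)c1cc([C@H](Cc2ccc(OCOC)cc2OCOC)[B-]3(CCl)OC(C)(C)C(C)(C)O3)c(OC)c(OCOC)c1OC | intermediate
21 | 2-{(2S)-3-[2,4-bis(methoxymethoxy)phenyl]-2-[2,4-dimethoxy-3-(methoxymethoxy)-5-(2-methylbut-3-en-2-yl)phenyl]propyl}-4,4,5,5-tetramethyl-1,3,2-dioxaborolane | C=CC(C)(C)c1cc([C@H](Cc2ccc(OCOC)cc2OCOC)CB3OC(C)(C)C(C)(C)O3)c(OC)c(OCOC)c1OC | intermediate
22 | (2S)-3-[2,4-bis(methoxymethoxy)phenyl]-2-[2,4-dimethoxy-3-(methoxymethoxy)-5-(2-methylbut-3-en-2-yl)phenyl]propan-1-ol | C=CC(C)(C)c1cc([C@H](Cc2ccc(OCOC)cc2OCOC)CO)c(OC)c(OCOC)c1OC | intermediate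
23 | (2S)-3-[2,4-bis(methoxymethoxy)phenyl]-2-[2,4-dimethoxy-3-(methoxymethoxy)-5-(2-methylbut-3-en-2-yl)phenyl]propyl methanesulfonate | C=CC(C)(C)c1cc([C@H](Cc2ccc(OCOC)cc2OCOC)COS(C)(=O)=O)c(OC)c(OCOC)c1OC | intermediate
24 | (2S)-3-(2,4-dihydroxyphenyl)-2-[3-hydroxy-2,4-dimethoxy-5-(2-methylbut-3-en-2-yl)phenyl]propyl methanesulfonate | C=CC(C)(C)c1cc([C@H](Cc2ccc(O)cc2O)COS(C)(=O)=O)c(OC)c(O)c1OC | intermediate
25 | (3S)-3-[3-hydroxy-2,4-dimethoxy-5-(2-methylbut-3-en-2-yl)phenyl]-3,4-dihydro-2H-chromen-7-ol | C=CC(C)(C)c1cc([C@H]2COc3cc(O)ccc3C2)c(OC)c(O)c1OC | target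

**Totals**

Total step count: 11. Longest linear sequence: 7 steps (steps 1, 2, 4, 8, 9, 10, 11 from syringol; the A-ring branch through steps 5, 6, 7 is equally long).

**Steps most likely to fail**

Step 8. Direct transfer of the B-ring aryl group from boron to palladium (biaryl formation) may outrun the metalate shift. Heck-type insertion at the 1,1-dimethylallyl alkene may compete. Facial discrimination may be poor because both aryl partners carry ortho oxygen substituents. The fallback replaces the three-component coupling by an enantiotopic-group-selective Suzuki–Miyaura coupling of a geminal bis(boronate); it sets out from aldehyde 12 and from bromide 10 (through aryllithium 17) and returns to the route at boronate 19. Aldehyde 12 would be reduced (NaBH4, MeOH, 0 °C) to [2,4-bis(methoxymethoxy)phenyl]methanol F1, which is converted under neutral conditions (PPh3, NCS, THF) into 1-(chloromethyl)-2,4-bis(methoxymethoxy)benzene F2, used without storage. Alkylation of lithiated bis(pinacolboryl)methane (LiTMP, THF, 0 °C) with F2 should give 2,2'-{2-[2,4-bis(methoxymethoxy)phenyl]ethane-1,1-diyl}bis(4,4,5,5-tetramethyl-1,3,2-dioxaborolane) F3. In parallel, aryllithium 17, generated from 10 as in step 8, is quenched with iodine to give 1-iodo-2,4-dimethoxy-3-(methoxymethoxy)-5-(2-methylbut-3-en-2-yl)benzene F4. Coupling of F3 with F4 (Pd(OAc)2, TADDOL-derived phosphoramidite of the appropriate configuration, KOH, dioxane/H2O, rt) should replace one of the two enantiotopic boryl groups by the B-ring aryl and give 19.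

Step 4. The aryl metal may attack the unsubstituted α-carbon of the allylic ester and give the linear prenyl arene, or both bromines may undergo exchange. The fallback moves the C–C bond formation to a palladium-catalysed coupling on a monobromide; it sets out from 2 and returns at 10. One equivalent of NBS (MeCN, 0 °C) should convert 2 into 1-bromo-2,4-dimethoxy-3-(methoxymethoxy)benzene F5. A γ-selective Suzuki–Miyaura coupling of F5 with 3-methylbut-2-enylboronic acid pinacol ester (Pd precatalyst with a biarylphosphine ligand chosen for branched selectivity, K3PO4, aqueous THF) should give 1,3-dimethoxy-2-(methoxymethoxy)-4-(2-methylbut-3-en-2-yl)benzene F6. A second NBS bromination, directed ortho and para by the two methoxy groups to the open position remote from the tertiary alkyl group, gives 10.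

Step 11. During acid removal of the acetals the mesylate may be lost by solvolysis or by participation of the neighbouring 2′-methoxy oxygen, and the electron-rich phenoxides may oxidise or alkylate intermolecularly during base closure. The fallback deprotects before any leaving group is present and closes the ring by redox condensation; it sets out from alcohol 22 and returns at target 25. Treatment of 22 with HCl in MeOH (40 °C) should give (2S)-3-(2,4-dihydroxyphenyl)-2-[3-hydroxy-2,4-dimethoxy-5-(2-methylbut-3-en-2-yl)phenyl]propan-1-ol F7. An intramolecular Mitsunobu etherification of F7 (PPh3, DIAD, THF, 0 °C → rt, high dilution) between the primary alcohol and the ring-A 2-hydroxyl, the only phenol able to form a six-membered ring, gives 25 with C3 untouched.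

**Further compounds**

F1 | step 8 | [2,4-bis(methoxymethoxy)phenyl]methanol | COCOc1ccc(CO)c(OCOC)c1
F2 | step 8 | 1-(chloromethyl)-2,4-bis(methoxymethoxy)benzene | COCOc1ccc(CCl)c(OCOC)c1
F3 | step 8 | 2,2'-{2-[2,4-bis(methoxymethoxy)phenyl]ethane-1,1-diyl}bis(4,4,5,5-tetramethyl-1,3,2-dioxaborolane) | COCOc1ccc(CC(B2OC(C)(C)C(C)(C)O2)B2OC(C)(C)C(C)(C)O2)c(OCOC)c1
F4 | step 8 | 1-iodo-2,4-dimethoxy-3-(methoxymethoxy)-5-(2-methylbut-3-en-2-yl)benzene | C=CC(C)(C)c1cc(I)c(OC)c(OCOC)c1OC
F5 | step 4 | 1-bromo-2,4-dimethoxy-3-(methoxymethoxy)benzene | COCOc1c(OC)ccc(Br)c1OC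
F6 | step 4 | 1,3-dimethoxy-2-(methoxymethoxy)-4-(2-methylbut-3-en-2-yl)benzene | C=CC(C)(C)c1ccc(OC)c(OCOC)c1OC
F7 | step 11 | (2S)-3-(2,4-dihydroxyphenyl)-2-[3-hydroxy-2,4-dimethoxy-5-(2-methylbut-3-en-2-yl)phenyl]propan-1-ol | C=CC(C)(C)c1cc([C@H](Cc2ccc(O)cc2O)CO)c(OC)c(O)c1OC
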